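**Strategy.** Ring atoms are numbered C1 (ketone), C2=C3 (alkene), C4 (acetoxy carbon), C5 (pentenyl carbon). The cyclopentenone is assembled from two acyclic pieces: a β-keto acid phosphonate carrying C5, C1 and C2 with the pentenyl chain, and an α,α-diacetoxy ketone carrying C3 and C4 with the acid chain. In one pot an organocatalytic decarboxylative aldol joins C5 to C4 enantioselectively, the new alkoxide takes an acetyl group from the neighbouring acylal (installing the C4 acetate, unmasking the C3 aldehyde), and an intramolecular Horner–Wadsworth–Emmons olefination closes C2=C3. The step exploits that C3 and C4 of the ring are a masked α-ketoaldehyde whose own protecting group becomes the tertiary acetate.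

Key step: step 5

Remark on the chemistry: C5 is epimerizable through the enol of the C1 ketone, and the target, with its two carbon chains trans on the ring, is taken to be the more stable C5 epimer; 9-tert-butoxy-9-oxononanoic acid is taken as commercially available.

Step 1
Reactants: 1 dimethyl (2-oxopropyl)phosphonate; 2 (2Z)-1-bromopent-2-ene
Product: 3 dimethyl [(5Z)-2-oxooct-5-en-1-yl]phosphonate
Conditions: LiN(i-Pr)2 (2.1 equiv), THF, −78 to 0 °C; then 2, −78 °C to rt; dilute HCl work-up
Reagents that add atoms: none
Why: γ-Alkylation of a β-ketophosphonate dianion, in which the more basic terminal carbanion reacts by SN2 at the primary allylic carbon, so the Z-alkene is carried over unchanged and no stereocentre is formed.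

Step 2
Reactants: 3 dimethyl [(5Z)-2-oxooct-5-en-1-yl]phosphonate
Product: 4 (4Z)-2-[2-(dimethoxyphosphoryl)acetyl]hept-4-enoic acid (racemic, stereocentre labile)
Conditions: LiN(i-Pr)2 (2.1 equiv), THF, −78 °C; dry CO2, −78 °C; cold 1 M HCl, extraction and concentration below 10 °C; used at once
Reagents that add atoms: carbon dioxide, O=C=O
Why: Carboxylation of the same dianion site as in step 1 should give the β-keto acid, which is kept cold because β-keto acids decarboxylate on warming; its stereocentre is lost again in step 5.

Step 3
Reactants: 5 9-tert-butoxy-9-oxononanoic acid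
Product: 7 tert-butyl 10-diazo-9-oxodecanoate, via acid chloride 6 (not isolated)
Conditions: 1-chloro-N,N,2-trimethylprop-1-en-1-amine (1.1 equiv), CH2Cl2, 0 °C to rt; then CH2N2 (2.5 equiv), Et2O, 0 °C
Reagents that add atoms: diazomethane, C=[N+]=[N-]
Why: Acid chloride formation under neutral conditions spares the tert-butyl ester, and acylation of diazomethane (first stage of the Arndt–Eistert sequence) gives the diazoketone, the second equivalent of diazomethane taking up the HCl.

Step 4
Reactants: 7 tert-butyl 10-diazo-9-oxodecanoate
Product: 9 tert-butyl 10,10-bis(acetyloxy)-9-oxodecanoate, via ketoaldehyde 8 (not isolated)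
Conditions: dimethyldioxirane (1.2 equiv), acetone, 0 °C; evaporate; then Ac2O (3 equiv), Sc(OTf)3 (1 mol %), MeCN, 0 °C
Reagents that add atoms: dimethyldioxirane, CC1(C)OO1; acetic anhydride, CC(=O)OC(C)=O
Why: Dioxirane oxidation of an α-diazoketone gives the α-ketoaldehyde with loss of N2, and Lewis-acid-catalysed acylal formation is selective for the aldehyde over the ketone, the short cold exposure being chosen to leave the tert-butyl ester intact.

Step 5
Reactants: 4 (4Z)-2-[2-(dimethoxyphosphoryl)acetyl]hept-4-enoic acid; 9 tert-butyl 10,10-bis(acetyloxy)-9-oxodecanoate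
Product: 12 tert-butyl 8-[(1S)-1-(acetyloxy)-4-oxo-5-[(2Z)-pent-2-en-1-yl]cyclopent-2-en-1-yl]octanoate (both C5 epimers), via aldol adduct 10 (not isolated), via acetoxy aldehyde 11 (not isolated)
Conditions: one pot: 4 (1.2 equiv), 9, the N-[3,5-bis(trifluoromethyl)phenyl]squaramide catalyst derived from 9-amino-9-deoxy-epi-quinidine or 9-amino-9-deoxy-epi-quinine (10 mol %, the pseudoenantiomer being chosen for the required ketone face), toluene/THF, −20 to 0 °C until CO2 evolution ends; then LiCl (2 equiv), i-Pr2NEt (2 equiv), MeCN, 0 °C; pH 5 buffer quench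
Reagents that add atoms: none
Why: Proposed new method: the catalyst amine forms an ion pair with keto acid 4 while the squaramide N–H bonds bind the ketone of 9, which two α-acyloxy groups activate; the enol carbon C5 adds to one face of that ketone and CO2 is lost, so the carboxyl group fixes the regiochemistry (C5, not the phosphonate carbon) and the catalyst fixes C4. After LiCl and amine base are added, the tertiary alkoxide of 10 attacks a neighbouring acetate through a five-membered orthoester, the resulting hemiacylal expels acetate, and aldehyde 11, with the C4 acetate in place and retro-aldol thereby blocked, is closed by the lithium-chelated phosphonate carbanion to the C2=C3 bond. The closest known reaction types are the amine-catalysed enantioselective decarboxylative aldol of β-keto acids with activated ketones, base-induced 1,2-acyl migration, and the aldol/Horner–Wadsworth–Emmons annulation of β-ketophosphonates with 1,2-dicarbonyl compounds; new are the acylal-masked ketoaldehyde as acceptor and the merger into one pot. The ring closure is a 5-(enolendo)-exo-trig olefination, formally disfavoured by the ring-closure rules for enolates but well established for γ-oxo-β-ketophosphonates, whose phosphorus-stabilised carbanion is not held in the enolate plane. C4 is set by the catalyst (the pseudoenantiomer that gives (9R)-10 is used), whereas C5 is not controlled here and is corrected in step 6. The step needs ketone-over-aldehyde selectivity (secured by the acylal mask), acyl transfer faster than retro-aldol (secured by the activated, adjacent acetate), and olefination faster than E1cB loss of acetate from 12 (secured by the weak base, low temperature and buffered quench).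

Step 6
Reactants: 12 tert-butyl 8-[(1S)-1-(acetyloxy)-4-oxo-5-[(2Z)-pent-2-en-1-yl]cyclopent-2-en-1-yl]octanoate (both C5 epimers)
Product: 14 8-[(1S,5S)-1-(acetyloxy)-4-oxo-5-[(2Z)-pent-2-en-1-yl]cyclopent-2-en-1-yl]octanoic acid, via C5-epimeric acid mixture 13 (not isolated)
Conditions: TFA/CH2Cl2 (1:3), 0 °C to rt; evaporate; then camphorsulfonic acid (10 mol %), CH2Cl2, rt until the C5 ratio is constant; chromatography, minor epimer resubmitted
Reagents that add atoms: none
Why: Acidolysis of the tert-butyl ester frees the acid, and acid-catalysed enolization of the C1 ketone toward C5 should equilibrate that centre to the (5S) epimer with the pentenyl chain trans to the acid chain; acid is used because base would expel the C4 acetate by E1cB, whereas acid ionization of that acetate would require a destabilised oxocyclopentenyl cation.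

**Compound list**

1 | dimethyl (2-oxopropyl)phosphonate | CC(=O)CP(=O)(OC)OC | starting material
2 | (2Z)-1-bromopent-2-ene | CC/C=C\CBr | starting material
3 | dimethyl [(5Z)-2-oxooct-5-en-1-yl]phosphonate | CC/C=C\CCC(=O)CP(=O)(OC)OC | intermediate
4 | (4Z)-2-[2-(dimethoxyphosphoryl)acetyl]hept-4-enoic acid (racemic) | CC/C=C\CC(C(=O)O)C(=O)CP(=O)(OC)OC | intermediate
5 | 9-tert-butoxy-9-oxononanoic acid | CC(C)(C)OC(=O)CCCCCCCC(=O)O | starting material
6 | tert-butyl 9-chloro-9-oxononanoate | CC(C)(C)OC(=O)CCCCCCCC(=O)Cl | intermediate
7 | tert-butyl 10-diazo-9-oxodecanoate | CC(C)(C)OC(=O)CCCCCCCC(=O)C=[N+]=[N-] | intermediate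
8 | tert-butyl 9,10-dioxodecanoate | CC(C)(C)OC(=O)CCCCCCCC(=O)C=O | intermediate
9 | tert-butyl 10,10-bis(acetyloxy)-9-oxodecanoate | CC(C)(C)OC(=O)CCCCCCCC(=O)C(OC(C)=O)OC(C)=O | intermediate
10 | tert-butyl (9R,12Z)-9-[bis(acetyloxy)methyl]-10-[2-(dimethoxyphosphoryl)acetyl]-9-hydroxypentadec-12-enoate (C10 epimers) | CC/C=C\CC(C(=O)CP(=O)(OC)OC)[C@](O)(CCCCCCCC(=O)OC(C)(C)C)C(OC(C)=O)OC(C)=O | intermediate
11 | tert-butyl (9R,12Z)-9-(acetyloxy)-10-[2-(dimethoxyphosphoryl)acetyl]-9-formylpentadec-12-enoate (C10 epimers) | CC/C=C\CC(C(=O)CP(=O)(OC)OC)[C@](OC(C)=O)(CCCCCCCC(=O)OC(C)(C)C)C=O | intermediate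
12 | tert-butyl 8-[(1S)-1-(acetyloxy)-4-oxo-5-[(2Z)-pent-2-en-1-yl]cyclopent-2-en-1-yl]octanoate (both C5 epimers) | CC/C=C\CC1C(=O)C=C[C@]1(CCCCCCCC(=O)OC(C)(C)C)OC(C)=O | intermediate
13 | 8-[(1S)-1-(acetyloxy)-4-oxo-5-[(2Z)-pent-2-en-1-yl]cyclopent-2-en-1-yl]octanoic acid (both C5 epimers) | CC/C=C\CC1C(=O)C=C[C@]1(CCCCCCCC(=O)O)OC(C)=O | intermediate
14 | 8-[(1S,5S)-1-(acetyloxy)-4-oxo-5-[(2Z)-pent-2-en-1-yl]cyclopent-2-en-1-yl]octanoic acid | CC/C=C\C[C@@H]1C(=O)C=C[C@]1(CCCCCCCC(=O)O)OC(C)=O | target

**Count.** Total steps: 6. Longest linear sequence: 4 steps (1, 2, 5, 6 or 3, 4, 5, 6).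

**Steps most likely to fail**

Step 5 (Proposed new method). Keto acid 4 may decarboxylate before it forms the C–C bond, the catalyst may discriminate poorly between the faces of the ketone of 9, adduct 10 may undergo retro-aldol before the acetyl group moves, and the product may lose acetate by E1cB in the basic second phase. The fallback uses known chemistry, sets out from 7 and 3, and returns to the route at 12. Diazoketone 7 is oxidized to 8 as in step 4 and condensed at its aldehyde with (S)-2-(anilinomethyl)pyrrolidine (toluene, 4 Å sieves) to give the keto aminal of 8 with (S)-2-(anilinomethyl)pyrrolidine F1, a 2-acyl-3-phenyl-1,3-diazabicyclo[3.3.0]octane with the acyl group cis to the ring-fusion hydrogen. The dianion of 3 (LiN(i-Pr)2, 2.1 equiv; then MgBr2·OEt2, THF, −78 °C) adds to the ketone under chelation control, with magnesium bridging the ketone oxygen and the pyrrolidine nitrogen and attack from the side of the aminal hydrogen; this should give the (R)-configured carbinol as the aminal-protected tertiary aldol adduct F2. Cold 2 % aqueous HCl/Et2O releases the auxiliary and gives tert-butyl (9R,12Z)-10-[2-(dimethoxyphosphoryl)acetyl]-9-formyl-9-hydroxypentadec-12-enoate F3. LiCl/i-Pr2NEt in MeCN closes the ring by intramolecular Horner–Wadsworth–Emmons olefination to tert-butyl 8-[(1S)-1-hydroxy-4-oxo-5-[(2Z)-pent-2-en-1-yl]cyclopent-2-en-1-yl]octanoate F4. Ac2O with Sc(OTf)3 (cat.) in MeCN at −20 °C acetylates the tertiary alcohol without base and gives 12.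

Step 2. The β-keto acid may decarboxylate during acidification and concentration, and the second deprotonation at the now secondary carbon may be incomplete. The fallback sets out from 3 and returns at 4. The dianion of 3 is trapped with Boc2O instead of CO2 to give tert-butyl (4Z)-2-[2-(dimethoxyphosphoryl)acetyl]hept-4-enoate F5, which is stable, can be chromatographed and stored, and is cleaved to 4 with TFA/CH2Cl2 at 0 °C (evaporation with toluene below 10 °C) immediately before step 5.

Step 4. The tert-butyl ester may be cleaved under the Lewis-acidic acetic anhydride conditions, and ketoaldehyde 8 may hydrate or oligomerize so that acylal formation stalls. The fallback sets out from 7 and returns at 9. Bromine (1 equiv, CH2Cl2, 0 °C) converts the diazoketone with loss of N2 into tert-butyl 10,10-dibromo-9-oxodecanoate F6, and double substitution with AgOAc (2.2 equiv) in AcOH at 60 °C gives 9 without an oxidant or a Lewis acid.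

**Further compounds**

F1 | step 5 | keto aminal of 8 with (S)-2-(anilinomethyl)pyrrolidine | CC(C)(C)OC(=O)CCCCCCCC(=O)[C@H]1N(c2ccccc2)C[C@@H]2CCCN12
F2 | step 5 | aminal-protected tertiary aldol adduct | CC/C=C\CC(C(=O)CP(=O)(OC)OC)[C@](O)(CCCCCCCC(=O)OC(C)(C)C)[C@H]1N(c2ccccc2)C[C@@H]2CCCN12
F3 | step 5 | tert-butyl (9R,12Z)-10-[2-(dimethoxyphosphoryl)acetyl]-9-formyl-9-hydroxypentadec-12-enoate | CC/C=C\CC(C(=O)CP(=O)(OC)OC)[C@](O)(CCCCCCCC(=O)OC(C)(C)C)C=O
F4 | step 5 | tert-butyl 8-[(1S)-1-hydroxy-4-oxo-5-[(2Z)-pent-2-en-1-yl]cyclopent-2-en-1-yl]octanoate | CC/C=C\CC1C(=O)C=C[C@]1(CCCCCCCC(=O)OC(C)(C)C)O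
F5 | step 2 | tert-butyl (4Z)-2-[2-(dimethoxyphosphoryl)acetyl]hept-4-enoate | CC/C=C\CC(C(=O)OC(C)(C)C)C(=O)CP(=O)(OC)OC
F6 | step 4 | tert-butyl 10,10-dibromo-9-oxodecanoate | CC(C)(C)OC(=O)CCCCCCCC(=O)C(Br)Br
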